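The route rests on cutting the bond between the syringyl ring and C1, the doubly benzylic carbon of the tetralin ring. C1 is held as the lactol carbon of a cis-3,4-disubstituted tetrahydrofuran: its ring oxygen is the future free CH2OH on C3, whereas the CH2O on C2, which cannot bridge to C1, already carries the sulfate. In one operation an aryl Grignard reagent adds to this lactol (either C1 epimer) and acid then ionises C1, so that the tethered trioxygenated ring closes the C1–C8a bond of the tetralin by Friedel–Crafts attack, sets C1 trans to C2 and releases the C3 hydroxymethyl group.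

Key step: step 8

Numbering: tetralin atoms C1 (bears the aryl group), C2 (bears CH2OSO3H), C3 (bears CH2OH), C4 (CH2), C4a and C8a (ring-fusion carbons, C8a bonded to C1). The same labels are used for these carbons in all open-chain and furanoid precursors.

Assumption: the sulfate monoesters 10, 14 and 15 (and F3, F5) are handled as sodium salts and drawn as neutral hydrogen sulfates; 16 is liberated on an H+ resin at the end of step 9.

Step 1
Reactants: 1 4-(benzyloxy)-3,5-dimethoxybenzaldehyde; 2 dimethyl succinate
Product: 3 (E)-4-[4-(benzyloxy)-3,5-dimethoxyphenyl]-3-(methoxycarbonyl)but-3-enoic acid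
Conditions: t-BuOK, t-BuOH, reflux; then aq. HCl
Reagents that add atoms: none
Why: Stobbe condensation (aldol addition, lactonisation to the paraconate, E1cB opening) should give the (E)-alkylidene half-ester and thereby differentiates the two carboxyl groups as acid and methyl ester.

Step 2
Reactants: 3 (E)-half-ester
Product: 4 (3S)-4-[4-(benzyloxy)-3,5-dimethoxyphenyl]-3-(methoxycarbonyl)butanoic acid
Conditions: H2 (5 bar), [Rh(cod)(Et-DuPhos)]BF4 (1 mol %, ligand antipode chosen to deliver the S acid), MeOH, rt
Reagents that add atoms: none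
Why: Rh–bisphospholane asymmetric hydrogenation of an itaconate-type half-ester, in which two-point binding of alkene and carboxylate fixes the face, should set the C3 stereocentre, and the benzyl ether is inert to the homogeneous catalyst.

Step 3
Reactants: 4 (3S)-half-ester acid
Product: 5 (4S)-4-[4-(benzyloxy)-3,5-dimethoxybenzyl]dihydrofuran-2(3H)-one
Conditions: KOH (1.0 equiv), EtOH; CaCl2, NaBH4, EtOH, −10 °C → rt; then 2 M HCl
Reagents that add atoms: none
Why: Chemoselective borohydride reduction (Ca(BH4)2 reduces the methyl ester but not the potassium carboxylate) followed by acid lactonisation gives the β-substituted butyrolactone, in which C3 is no longer α to a carbonyl group and cannot epimerise.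

Step 4
Reactants: 5 (4S)-lactone
Product: 7 (3R,4S)-4-[4-(benzyloxy)-3,5-dimethoxybenzyl]-3-(dimethoxymethyl)dihydrofuran-2(3H)-one, via silyl ketene acetal 6 (not isolated)
Conditions: LDA, THF, −78 °C, then TMSCl; HC(OMe)3, TMSOTf (10 mol %), CH2Cl2, −78 °C; aq. NaHCO3
Reagents that add atoms: trimethyl orthoformate COC(OC)OC
Why: Mukaiyama-type alkylation of the silyl ketene acetal by the dimethoxycarbenium ion from the orthoester introduces C1 as a masked aldehyde, and attack on the planar ketene acetal anti to the neighbouring arylmethyl group should set C2 trans to it on the lactone ring.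

Step 5
Reactants: 7 trans-acetal lactone
Product: 9 (3S,4S)-4-[4-(benzyloxy)-3,5-dimethoxybenzyl]-3-(hydroxymethyl)tetrahydrofuran-2-ol (anomer mixture), via diol acetal 8 (not isolated)
Conditions: LiAlH4, THF, 0 °C, aqueous NaOH work-up; then AcOH–H2O–THF (3:1:1), 35 °C
Reagents that add atoms: water O
Why: Hydride reduction of the lactone followed by mild acetal hydrolysis unmasks the C1 aldehyde, which can close a five-membered hemiacetal only with the C3 arm (the C2 arm would need a four-membered ring), so the two CH2OH groups are differentiated by ring size while C2 and C3 stay untouched (now 3,4-cis on the new ring).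

Step 6
Reactants: 9 lactol
Product: 10 [(3S,4S)-4-[4-(benzyloxy)-3,5-dimethoxybenzyl]-2-hydroxytetrahydrofuran-3-yl]methyl hydrogen sulfate
Conditions: SO3·pyridine (1.2 equiv), pyridine, 0 °C; aq. NaHCO3
Reagents that add atoms: sulfur trioxide–pyridine complex O=S(=O)([O-])[n+]1ccccc1
Why: O-sulfation with SO3·pyridine should take the only primary alcohol, because the hemiacetal hydroxyl is less nucleophilic and any anomeric sulfate reverts to the lactol on aqueous work-up.

Step 7
Reactants: 11 4-bromo-2,6-dimethoxyphenol
Product: 12 2-(benzyloxy)-5-bromo-1,3-dimethoxybenzene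
Conditions: BnBr, K2CO3, DMF, rt
Reagents that add atoms: benzyl bromide BrCc1ccccc1
Why: Williamson etherification of the phenoxide protects the phenol as the same benzyl ether that the other ring carries.

Step 8
Reactants: 10 lactol sulfate (sodium salt); 12 2-(benzyloxy)-5-bromo-1,3-dimethoxybenzene
Product: 15 [(1R,2S,3S)-7-(benzyloxy)-1-[4-(benzyloxy)-3,5-dimethoxyphenyl]-3-(hydroxymethyl)-6,8-dimethoxy-1,2,3,4-tetrahydronaphthalen-2-yl]methyl hydrogen sulfate, via aryl Grignard reagent 13 (not isolated), via benzylic carbinol 14 (not isolated)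
Conditions: 12, Mg, THF, 45 °C (gives 13, 3.5 equiv); 10, LaCl3·2LiCl, THF, −20 → 0 °C; solvent switch, then TFA–CH2Cl2 (1:9), 0 °C → rt; NaHCO3, MeOH–H2O
Reagents that add atoms: none
Why: The Grignard reagent first deprotonates the lactol, whose open hydroxy-aldehyde form then takes up a second equivalent at C1 to give both epimers of the benzylic alkoxide 14 (1,2-addition of an aryl Grignard reagent to a lactol; the alkyl sulfate monoanion, like the methyl sulfate left after a methylation with dimethyl sulfate, is inert to the organometallic, and LaCl3·2LiCl favours addition over enolisation of the α-branched aldehyde). TFA then ionises the electron-rich benzylic C1–O bond of either epimer to one planar p-alkoxybenzyl cation, so the step is stereoconvergent at C1; the closest known reactions are the acid-induced rearrangement of 2-aryl-4-benzyltetrahydrofuran lignans to aryltetralins and the TFA cyclisation of α-(hydroxybenzyl)-β-benzylbutyrolactones. The tetralin ring closes by 6-exo-trig Friedel–Crafts attack of C8a (ortho to the CH2 of the tethered ring, activated by ortho- and para-OMe) on the exocyclic C1 cation, while reversible capture of the cation by the C3 hydroxymethyl oxygen (5-exo) or by the sulfate only stores it. C1 is set in this closure: in the chair-like transition state the C2 and C3 arms and the pendant aryl group are pseudo-equatorial, which should give 1,2-trans (1R) next to the 2S,3S centres carried unchanged from 10. The step needs the pendant aryl to be bonded to C1 before any C1 cation exists (otherwise the tethered ring would attack a lactol oxocarbenium ion and the aryl would later enter a tetralinyl cation with uncertain facial sense), a single aryl regiochemistry and a single ring-closure site; the anionic first stage, the bromine-defined ipso carbon of 12 and the C2-symmetric substitution of the tethered ring secure these. The C3 CH2OH is released from the lactol oxygen only here, after the C2 CH2O has been sulfated, so the two arms never need separate protection.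

Step 9
Reactants: 15 dibenzyl ether of the target
Product: 16 [(1R,2S,3S)-7-hydroxy-1-(4-hydroxy-3,5-dimethoxyphenyl)-3-(hydroxymethyl)-6,8-dimethoxy-1,2,3,4-tetrahydronaphthalen-2-yl]methyl hydrogen sulfate
Conditions: H2 (1 atm), 10% Pd/C, MeOH, rt; then Dowex 50W (H+ form)
Reagents that add atoms: none
Why: Catalytic hydrogenolysis should cleave both aryl benzyl ethers, while the alkyl sulfate monoester, the diarylmethine C1–H and the three stereocentres are inert to these conditions.

Compound list
1 | 4-(benzyloxy)-3,5-dimethoxybenzaldehyde | COc1cc(C=O)cc(OC)c1OCc1ccccc1 | starting material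
2 | dimethyl succinate | COC(=O)CCC(=O)OC | starting material
3 | (E)-4-[4-(benzyloxy)-3,5-dimethoxyphenyl]-3-(methoxycarbonyl)but-3-enoic acid | OC(=O)C/C(=C\c1cc(OC)c(OCc2ccccc2)c(OC)c1)C(=O)OC | intermediate
4 | (3S)-4-[4-(benzyloxy)-3,5-dimethoxyphenyl]-3-(methoxycarbonyl)butanoic acid | COc1cc(C[C@H](C(=O)OC)CC(=O)O)cc(OC)c1OCc1ccccc1 | intermediate
5 | (4S)-4-[4-(benzyloxy)-3,5-dimethoxybenzyl]dihydrofuran-2(3H)-one | O=C1C[C@H](Cc2cc(OC)c(OCc3ccccc3)c(OC)c2)CO1 | intermediate
6 | (3S)-3-[4-(benzyloxy)-3,5-dimethoxybenzyl]-5-(trimethylsilyloxy)-2,3-dihydrofuran (silyl ketene acetal) | C[Si](C)(C)OC1=C[C@H](Cc2cc(OC)c(OCc3ccccc3)c(OC)c2)CO1 | intermediate (not isolated)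
7 | (3R,4S)-4-[4-(benzyloxy)-3,5-dimethoxybenzyl]-3-(dimethoxymethyl)dihydrofuran-2(3H)-one (trans) | COC(OC)[C@@H]1C(=O)OC[C@H]1Cc1cc(OC)c(OCc2ccccc2)c(OC)c1 | intermediate
8 | (2S,3S)-2-[4-(benzyloxy)-3,5-dimethoxybenzyl]-3-(dimethoxymethyl)butane-1,4-diol | COC(OC)[C@H](CO)[C@@H](CO)Cc1cc(OC)c(OCc2ccccc2)c(OC)c1 | intermediate (not isolated)
9 | (3S,4S)-4-[4-(benzyloxy)-3,5-dimethoxybenzyl]-3-(hydroxymethyl)tetrahydrofuran-2-ol (3,4-cis, anomer mixture) | OC1OC[C@@H](Cc2cc(OC)c(OCc3ccccc3)c(OC)c2)[C@H]1CO | intermediate
10 | [(3S,4S)-4-[4-(benzyloxy)-3,5-dimethoxybenzyl]-2-hydroxytetrahydrofuran-3-yl]methyl hydrogen sulfate (anomer mixture) | OC1OC[C@@H](Cc2cc(OC)c(OCc3ccccc3)c(OC)c2)[C@H]1COS(=O)(=O)O | intermediate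
11 | 4-bromo-2,6-dimethoxyphenol | COc1cc(Br)cc(OC)c1O | starting material
12 | 2-(benzyloxy)-5-bromo-1,3-dimethoxybenzene | COc1cc(Br)cc(OC)c1OCc1ccccc1 | intermediate
13 | [4-(benzyloxy)-3,5-dimethoxyphenyl]magnesium bromide | COc1cc([Mg]Br)cc(OC)c1OCc1ccccc1 | intermediate (not isolated)
14 | (2S,3S)-2-{[4-(benzyloxy)-3,5-dimethoxyphenyl](hydroxy)methyl}-3-[4-(benzyloxy)-3,5-dimethoxybenzyl]-4-hydroxybutyl hydrogen sulfate (both carbinol epimers) | COc1cc(C(O)[C@H](COS(=O)(=O)O)[C@@H](CO)Cc2cc(OC)c(OCc3ccccc3)c(OC)c2)cc(OC)c1OCc1ccccc1 | intermediate (not isolated)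
15 | [(1R,2S,3S)-7-(benzyloxy)-1-[4-(benzyloxy)-3,5-dimethoxyphenyl]-3-(hydroxymethyl)-6,8-dimethoxy-1,2,3,4-tetrahydronaphthalen-2-yl]methyl hydrogen sulfate | COc1cc([C@@H]2c3c(cc(OC)c(OCc4ccccc4)c3OC)C[C@H](CO)[C@H]2COS(=O)(=O)O)cc(OC)c1OCc1ccccc1 | intermediate
16 | [(1R,2S,3S)-7-hydroxy-1-(4-hydroxy-3,5-dimethoxyphenyl)-3-(hydroxymethyl)-6,8-dimethoxy-1,2,3,4-tetrahydronaphthalen-2-yl]methyl hydrogen sulfate | COc1cc([C@@H]2c3c(cc(OC)c(O)c3OC)C[C@H](CO)[C@H]2COS(=O)(=O)O)cc(OC)c1O | target

Total step count: 9. Longest linear sequence: 8 steps (steps 1–6, 8 and 9); step 7 is a one-step side branch.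

Steps most likely to fail

Step 8 (key step). In the Grignard stage the transient α-branched aldehyde may enolise, which would epimerise C2 or eliminate the β-sulfate, or the sulfate salt may dissolve too poorly for the addition to go to completion. In the acid stage, E1 loss of H-2 or partial loss of benzyl ethers may compete with ring closure. The fallback keeps the sulfate away from the organometallic and separates the events. It sets out from lactol 9 (before sulfation) and bromide 12. Grignard reagent 13 is added to 9 to give the triol (2S,3S)-2-{[4-(benzyloxy)-3,5-dimethoxyphenyl](hydroxy)methyl}-3-[4-(benzyloxy)-3,5-dimethoxybenzyl]butane-1,4-diol F1. Catalytic camphorsulfonic acid in CH2Cl2 at 0 °C should then close only the five-membered ether from the C3 arm, giving the 2-aryl-tetrahydrofuran [(3S,4S)-2-[4-(benzyloxy)-3,5-dimethoxyphenyl]-4-[4-(benzyloxy)-3,5-dimethoxybenzyl]tetrahydrofuran-3-yl]methanol F2. Its single free primary alcohol is sulfated with SO3·pyridine to the corresponding hydrogen sulfate F3, and TFA in CH2Cl2 then effects the ring-opening/Friedel–Crafts rearrangement, coming back to the route at 15.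

Step 6. Chemoselectivity between the primary and the hemiacetal hydroxyl may be poor, or the lactol may undergo ring-chain side reactions in pyridine. The fallback masks the anomeric position first. It sets out from 9, which with catalytic HCl in MeOH gives the methyl acetal [(3S,4S)-4-[4-(benzyloxy)-3,5-dimethoxybenzyl]-2-methoxytetrahydrofuran-3-yl]methanol F4. Sulfation of its only hydroxyl with SO3·pyridine gives the acetal sulfate [(3S,4S)-4-[4-(benzyloxy)-3,5-dimethoxybenzyl]-2-methoxytetrahydrofuran-3-yl]methyl hydrogen sulfate F5, and mild hydrolysis (AcOH–H2O) returns to the route at 10.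

Step 4. Facial selectivity in the attack of the dimethoxycarbenium ion may be poor, or Lewis-acid-induced loss of methanol to the methoxymethylene lactone may erase the C2 centre. The fallback sets C2 under thermodynamic instead of kinetic control. It sets out from 5, which is formylated (HCO2Et, NaH, THF) to the hydroxymethylene lactone (4S)-4-[4-(benzyloxy)-3,5-dimethoxybenzyl]-3-(hydroxymethylene)dihydrofuran-2(3H)-one F6. This is acetalised (HC(OMe)3, TsOH, MeOH) and then stirred with catalytic NaOMe in MeOH, which adds methanol to any methoxymethylene lactone and equilibrates the α-centre to the more stable trans isomer, coming back to the route at 7.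

Further compounds
F1 | step 8 | (2S,3S)-2-{[4-(benzyloxy)-3,5-dimethoxyphenyl](hydroxy)methyl}-3-[4-(benzyloxy)-3,5-dimethoxybenzyl]butane-1,4-diol | COc1cc(C(O)[C@H](CO)[C@@H](CO)Cc2cc(OC)c(OCc3ccccc3)c(OC)c2)cc(OC)c1OCc1ccccc1
F2 | step 8 | [(3S,4S)-2-[4-(benzyloxy)-3,5-dimethoxyphenyl]-4-[4-(benzyloxy)-3,5-dimethoxybenzyl]tetrahydrofuran-3-yl]methanol | COc1cc(C2OC[C@@H](Cc3cc(OC)c(OCc4ccccc4)c(OC)c3)[C@H]2CO)cc(OC)c1OCc1ccccc1
F3 | step 8 | [(3S,4S)-2-[4-(benzyloxy)-3,5-dimethoxyphenyl]-4-[4-(benzyloxy)-3,5-dimethoxybenzyl]tetrahydrofuran-3-yl]methyl hydrogen sulfate | COc1cc(C2OC[C@@H](Cc3cc(OC)c(OCc4ccccc4)c(OC)c3)[C@H]2COS(=O)(=O)O)cc(OC)c1OCc1ccccc1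
F4 | step 6 | [(3S,4S)-4-[4-(benzyloxy)-3,5-dimethoxybenzyl]-2-methoxytetrahydrofuran-3-yl]methanol | COC1OC[C@@H](Cc2cc(OC)c(OCc3ccccc3)c(OC)c2)[C@H]1CO
F5 | step 6 | [(3S,4S)-4-[4-(benzyloxy)-3,5-dimethoxybenzyl]-2-methoxytetrahydrofuran-3-yl]methyl hydrogen sulfate | COC1OC[C@@H](Cc2cc(OC)c(OCc3ccccc3)c(OC)c2)[C@H]1COS(=O)(=O)O
F6 | step 4 | (4S)-4-[4-(benzyloxy)-3,5-dimethoxybenzyl]-3-(hydroxymethylene)dihydrofuran-2(3H)-one | OC=C1C(=O)OC[C@H]1Cc1cc(OC)c(OCc2ccccc2)c(OC)c1
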